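**Retrosynthetic overview**
1. Pestalone D ← removal of three MOM ethers ← keto-aldehyde 21 ← stepwise oxidation of diol 17 ← LiAlH4 opening of 3-arylphthalide 16.
2. Phthalide 15 ← key C–C bond: intermolecular aldol addition of the magnesium phenolate of ring A (12, an aromatic enolate with one free ortho carbon) to the formyl group of ring B aldehyde-ester 10, trapped by lactonisation.
3. Ring A 12 ← dibromination of orcinol monomethyl ether 11. Ring B 10 ← 3,5-dihydroxybenzaldehyde 1 by MOM protection, acetalisation, 2,6-dibromination and two Br/Li exchanges (prenyl, then CO2Me).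
4. Rings: both benzene rings are bought. The only ring formed is the γ-lactone in step 8, and it is opened again in step 10.

Assumption: the target has no stereocentre, so no enantiocontrol is needed; the single stereocentre in intermediates 14–18 is racemic and is erased in step 12.

**Route**

Step 1
Reactants: 1 3,5-dihydroxybenzaldehyde
Product: 2 3,5-bis(methoxymethoxy)benzaldehyde
Conditions: MOMCl (2.5 equiv), i-Pr2NEt (3 equiv), CH2Cl2, 0 °C → rt
Reagents that add atoms: chloromethyl methyl ether (MOMCl), COCCl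
Why: Williamson-type O-alkylation (MOM protection) of both phenols leaves the aldehyde untouched and gives ethers that survive organolithiums yet cleave with mild acid at the end.

Step 2
Reactants: 2 3,5-bis(methoxymethoxy)benzaldehyde
Product: 3 3,5-bis(methoxymethoxy)benzaldehyde dimethyl acetal
Conditions: HC(OMe)3 (3 equiv), PPTS (2 mol%), MeOH, rt, 1 h; Et3N quench
Reagents that add atoms: trimethyl orthoformate, COC(OC)OC
Why: Acid-catalysed acetalisation with orthoformate as water scavenger masks the unhindered aldehyde against n-BuLi much faster than aryl MOM ethers are solvolysed under PPTS.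

Step 3
Reactants: 3 3,5-bis(methoxymethoxy)benzaldehyde dimethyl acetal
Product: 4 2,6-dibromo-3,5-bis(methoxymethoxy)benzaldehyde dimethyl acetal
Conditions: NBS (2.05 equiv), MeCN, 0 °C → rt, dark
Reagents that add atoms: N-bromosuccinimide (NBS), O=C1CCC(=O)N1Br
Why: Electrophilic aromatic bromination goes to the two positions that are para to one OMOM and ortho to the other before the crowded carbon between the two ethers, as in the usual 2,6-dihalogenation of 3,5-dialkoxybenzyl compounds, and gives a symmetric dibromide.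

Step 4
Reactants: 4 2,6-dibromo-3,5-bis(methoxymethoxy)benzaldehyde dimethyl acetal
Product: 7 2-bromo-3,5-bis(methoxymethoxy)-6-(3-methylbut-2-en-1-yl)benzaldehyde dimethyl acetal, via aryllithium 5 (not isolated), via arylcopper 6 (not isolated)
Conditions: n-BuLi (1.0 equiv), THF, −78 °C; CuBr·SMe2 (1.0 equiv), −78 → −40 °C; prenyl bromide (1.3 equiv), → 0 °C
Reagents that add atoms: prenyl bromide (1-bromo-3-methylbut-2-ene), CC(C)=CCBr
Why: Bromine–lithium exchange on the symmetric dibromide gives a single chelated aryllithium which, after transmetalation to copper, undergoes SN2 allylic substitution at the primary carbon of prenyl bromide.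

Step 5
Reactants: 7 2-bromo-3,5-bis(methoxymethoxy)-6-(3-methylbut-2-en-1-yl)benzaldehyde dimethyl acetal
Product: 9 methyl 2-(dimethoxymethyl)-4,6-bis(methoxymethoxy)-3-(3-methylbut-2-en-1-yl)benzoate, via aryllithium 8 (not isolated)
Conditions: n-BuLi (1.1 equiv), THF, −78 °C; cannulate into ClCO2Me (3 equiv), THF, −78 °C → rt
Reagents that add atoms: methyl chloroformate, COC(=O)Cl
Why: A second bromine–lithium exchange followed by acylation with excess chloroformate (inverse addition) installs the ester, and the 2,6-disubstituted ester formed is too hindered for a second addition.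

Step 6
Reactants: 9 methyl 2-(dimethoxymethyl)-4,6-bis(methoxymethoxy)-3-(3-methylbut-2-en-1-yl)benzoate
Product: 10 methyl 2-formyl-4,6-bis(methoxymethoxy)-3-(3-methylbut-2-en-1-yl)benzoate
Conditions: PPTS (0.2 equiv), acetone/H2O 9:1, 40 °C
Reagents that add atoms: water, O
Why: Acetal hydrolysis of an acyclic dimethyl acetal proceeds under PPTS in wet acetone, conditions that leave aryl MOM ethers, the ester and the trisubstituted alkene intact.

Step 7
Reactants: 11 3-methoxy-5-methylphenol (orcinol monomethyl ether)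
Product: 12 2,4-dibromo-5-methoxy-3-methylphenol
Conditions: NBS (2.0 equiv), MeCN, −20 → 0 °C
Reagents that add atoms: N-bromosuccinimide (NBS), O=C1CCC(=O)N1Br
Why: Electrophilic aromatic bromination takes the two positions para to OH and para to OMe (both next to the methyl), leaving the carbon between OH and OMe as the only free site, as in halogenation of other orcinol derivatives.

Step 8
Reactants: 12 2,4-dibromo-5-methoxy-3-methylphenol; 10 methyl 2-formyl-4,6-bis(methoxymethoxy)-3-(3-methylbut-2-en-1-yl)benzoate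
Product: 15 rac-3-(3,5-dibromo-2-hydroxy-6-methoxy-4-methylphenyl)-5,7-bis(methoxymethoxy)-4-(3-methylbut-2-en-1-yl)isobenzofuran-1(3H)-one, via bromomagnesium phenolate 13 (not isolated), via open-chain magnesium aldolate 14 (not isolated)
Conditions: 12 (1.1 equiv), EtMgBr (1.1 equiv), Et2O, 0 °C; swap to toluene; 10 (1.0 equiv), rt → 70 °C; aq NH4Cl
Reagents that add atoms: none
Why: This is an intermolecular aldol addition of an aromatic magnesium enolate (Casiraghi-type ortho-hydroxyalkylation) in which the phenolate binds the aldehyde at magnesium in a non-coordinating solvent and delivers its only free ortho carbon through a six-membered chelate, the alkoxide is then trapped by lactonisation onto the neighbouring ester so that retro-aldol and quinone-methide pathways are shut off, and the new stereocentre is formed racemic because it later becomes the ketone carbon.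

Step 9
Reactants: 15 rac-3-(3,5-dibromo-2-hydroxy-6-methoxy-4-methylphenyl)-5,7-bis(methoxymethoxy)-4-(3-methylbut-2-en-1-yl)isobenzofuran-1(3H)-one
Product: 16 rac-3-[3,5-dibromo-2-methoxy-6-(methoxymethoxy)-4-methylphenyl]-5,7-bis(methoxymethoxy)-4-(3-methylbut-2-en-1-yl)isobenzofuran-1(3H)-one
Conditions: MOMCl (2 equiv), i-Pr2NEt (3 equiv), Bu4NI (cat.), CH2Cl2, 0 °C → 40 °C
Reagents that add atoms: chloromethyl methyl ether (MOMCl), COCCl
Why: O-Alkylation (MOM protection) of the acidic dibromophenol is easy with the reactive MOMCl and removes the free phenol before the hydride, silylation and periodinane steps.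

Step 10
Reactants: 16 rac-3-[3,5-dibromo-2-methoxy-6-(methoxymethoxy)-4-methylphenyl]-5,7-bis(methoxymethoxy)-4-(3-methylbut-2-en-1-yl)isobenzofuran-1(3H)-one
Product: 17 rac-[3,5-dibromo-2-methoxy-6-(methoxymethoxy)-4-methylphenyl][2-(hydroxymethyl)-3,5-bis(methoxymethoxy)-6-(3-methylbut-2-en-1-yl)phenyl]methanol
Conditions: LiAlH4 (2 equiv), THF, 0 °C, 1 h; Fieser work-up
Reagents that add atoms: none
Why: Hydride reduction of the lactone opens it to the primary alcohol and the diaryl carbinol while aryl bromides, MOM ethers and the isolated alkene are inert at 0 °C, and the carbinol stereocentre stays racemic.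

Step 11
Reactants: 17 rac-[3,5-dibromo-2-methoxy-6-(methoxymethoxy)-4-methylphenyl][2-(hydroxymethyl)-3,5-bis(methoxymethoxy)-6-(3-methylbut-2-en-1-yl)phenyl]methanol
Product: 18 rac-[2-({[tert-butyl(dimethyl)silyl]oxy}methyl)-3,5-bis(methoxymethoxy)-6-(3-methylbut-2-en-1-yl)phenyl][3,5-dibromo-2-methoxy-6-(methoxymethoxy)-4-methylphenyl]methanol
Conditions: TBSCl (1.1 equiv), imidazole (2 equiv), CH2Cl2, 0 °C
Reagents that add atoms: tert-butyldimethylsilyl chloride (TBSCl), CC(C)(C)[Si](C)(C)Cl
Why: Selective silyl protection is sterically controlled, since the primary benzylic alcohol reacts while the tetra-ortho-substituted diaryl carbinol does not.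

Step 12
Reactants: 18 rac-[2-({[tert-butyl(dimethyl)silyl]oxy}methyl)-3,5-bis(methoxymethoxy)-6-(3-methylbut-2-en-1-yl)phenyl][3,5-dibromo-2-methoxy-6-(methoxymethoxy)-4-methylphenyl]methanol
Product: 19 [2-({[tert-butyl(dimethyl)silyl]oxy}methyl)-3,5-bis(methoxymethoxy)-6-(3-methylbut-2-en-1-yl)phenyl][3,5-dibromo-2-methoxy-6-(methoxymethoxy)-4-methylphenyl]methanone
Conditions: Dess–Martin periodinane (2.5 equiv), NaHCO3, CH2Cl2, rt
Reagents that add atoms: none
Why: Dess–Martin oxidation of the remaining secondary alcohol gives the benzophenone, no lactol or lactone can form because the primary alcohol is blocked, and the stereocentre is removed.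

Step 13
Reactants: 19 [2-({[tert-butyl(dimethyl)silyl]oxy}methyl)-3,5-bis(methoxymethoxy)-6-(3-methylbut-2-en-1-yl)phenyl][3,5-dibromo-2-methoxy-6-(methoxymethoxy)-4-methylphenyl]methanone
Product: 20 [3,5-dibromo-2-methoxy-6-(methoxymethoxy)-4-methylphenyl][2-(hydroxymethyl)-3,5-bis(methoxymethoxy)-6-(3-methylbut-2-en-1-yl)phenyl]methanone
Conditions: TBAF (1.2 equiv), AcOH (1.2 equiv), THF, 0 °C → rt
Reagents that add atoms: none
Why: Fluoride-mediated desilylation, buffered with acetic acid so that no strongly basic alkoxide persists, frees the primary alcohol, which may sit partly as its cyclic hemiketal.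

Step 14
Reactants: 20 [3,5-dibromo-2-methoxy-6-(methoxymethoxy)-4-methylphenyl][2-(hydroxymethyl)-3,5-bis(methoxymethoxy)-6-(3-methylbut-2-en-1-yl)phenyl]methanone
Product: 21 2-[3,5-dibromo-2-methoxy-6-(methoxymethoxy)-4-methylbenzoyl]-4,6-bis(methoxymethoxy)-3-(3-methylbut-2-en-1-yl)benzaldehyde
Conditions: Dess–Martin periodinane (1.5 equiv), NaHCO3, CH2Cl2, rt
Reagents that add atoms: none
Why: Dess–Martin oxidation of the primary benzylic alcohol (drawn from the open form of the hemiketal equilibrium) gives the aldehyde, and over-oxidation to a phthalide is impossible because the ketone is already in place.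

Step 15
Reactants: 21 2-[3,5-dibromo-2-methoxy-6-(methoxymethoxy)-4-methylbenzoyl]-4,6-bis(methoxymethoxy)-3-(3-methylbut-2-en-1-yl)benzaldehyde
Product: 22 Pestalone D, 2-(3,5-dibromo-2-hydroxy-6-methoxy-4-methylbenzoyl)-4,6-dihydroxy-3-(3-methylbut-2-en-1-yl)benzaldehyde
Conditions: 3 M aq HCl/THF 1:3, 45 °C; neutral work-up (pH 6–7)
Reagents that add atoms: none
Why: Acid-catalysed acetal hydrolysis removes all three MOM groups (those ortho to a carbonyl fastest) while the methyl ether, the aryl bromides and, at this mild temperature, the prenyl group survive, and there is no stereocentre to control.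

**Compound list**
1 | 3,5-dihydroxybenzaldehyde | O=Cc1cc(O)cc(O)c1 | starting material
2 | 3,5-bis(methoxymethoxy)benzaldehyde | COCOc1cc(C=O)cc(OCOC)c1 | intermediate
3 | 3,5-bis(methoxymethoxy)benzaldehyde dimethyl acetal | COCOc1cc(OCOC)cc(C(OC)OC)c1 | intermediate
4 | 2,6-dibromo-3,5-bis(methoxymethoxy)benzaldehyde dimethyl acetal | COCOc1cc(OCOC)c(Br)c(C(OC)OC)c1Br | intermediate
5 | [3-bromo-2-(dimethoxymethyl)-4,6-bis(methoxymethoxy)phenyl]lithium | COCOc1cc(OCOC)c([Li])c(C(OC)OC)c1Br | intermediate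
6 | [3-bromo-2-(dimethoxymethyl)-4,6-bis(methoxymethoxy)phenyl]copper | COCOc1cc(OCOC)c([Cu])c(C(OC)OC)c1Br | intermediate
7 | 2-bromo-3,5-bis(methoxymethoxy)-6-(3-methylbut-2-en-1-yl)benzaldehyde dimethyl acetal | COCOc1cc(OCOC)c(CC=C(C)C)c(C(OC)OC)c1Br | intermediate
8 | [2-(dimethoxymethyl)-4,6-bis(methoxymethoxy)-3-(3-methylbut-2-en-1-yl)phenyl]lithium | COCOc1cc(OCOC)c(CC=C(C)C)c(C(OC)OC)c1[Li] | intermediate
9 | methyl 2-(dimethoxymethyl)-4,6-bis(methoxymethoxy)-3-(3-methylbut-2-en-1-yl)benzoate | COC(=O)c1c(OCOC)cc(OCOC)c(CC=C(C)C)c1C(OC)OC | intermediate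
10 | methyl 2-formyl-4,6-bis(methoxymethoxy)-3-(3-methylbut-2-en-1-yl)benzoate | COC(=O)c1c(OCOC)cc(OCOC)c(CC=C(C)C)c1C=O | intermediate
11 | 3-methoxy-5-methylphenol | COc1cc(C)cc(O)c1 | starting material
12 | 2,4-dibromo-5-methoxy-3-methylphenol | COc1cc(O)c(Br)c(C)c1Br | intermediate
13 | bromomagnesium 2,4-dibromo-5-methoxy-3-methylphenolate | COc1cc(O[Mg]Br)c(Br)c(C)c1Br | intermediate
14 | rac-methyl 2-[(3,5-dibromo-2-hydroxy-6-methoxy-4-methylphenyl)(bromomagnesiooxy)methyl]-4,6-bis(methoxymethoxy)-3-(3-methylbut-2-en-1-yl)benzoate | COC(=O)c1c(OCOC)cc(OCOC)c(CC=C(C)C)c1C(O[Mg]Br)c1c(O)c(Br)c(C)c(Br)c1OC | intermediate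
15 | rac-3-(3,5-dibromo-2-hydroxy-6-methoxy-4-methylphenyl)-5,7-bis(methoxymethoxy)-4-(3-methylbut-2-en-1-yl)isobenzofuran-1(3H)-one | O=C1OC(c2c(O)c(Br)c(C)c(Br)c2OC)c2c(CC=C(C)C)c(OCOC)cc(OCOC)c12 | intermediate
16 | rac-3-[3,5-dibromo-2-methoxy-6-(methoxymethoxy)-4-methylphenyl]-5,7-bis(methoxymethoxy)-4-(3-methylbut-2-en-1-yl)isobenzofuran-1(3H)-one | O=C1OC(c2c(OCOC)c(Br)c(C)c(Br)c2OC)c2c(CC=C(C)C)c(OCOC)cc(OCOC)c12 | intermediate
17 | rac-[3,5-dibromo-2-methoxy-6-(methoxymethoxy)-4-methylphenyl][2-(hydroxymethyl)-3,5-bis(methoxymethoxy)-6-(3-methylbut-2-en-1-yl)phenyl]methanol | OCc1c(OCOC)cc(OCOC)c(CC=C(C)C)c1C(O)c1c(OCOC)c(Br)c(C)c(Br)c1OC | intermediate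
18 | rac-[2-({[tert-butyl(dimethyl)silyl]oxy}methyl)-3,5-bis(methoxymethoxy)-6-(3-methylbut-2-en-1-yl)phenyl][3,5-dibromo-2-methoxy-6-(methoxymethoxy)-4-methylphenyl]methanol | CC(C)(C)[Si](C)(C)OCc1c(OCOC)cc(OCOC)c(CC=C(C)C)c1C(O)c1c(OCOC)c(Br)c(C)c(Br)c1OC | intermediate
19 | [2-({[tert-butyl(dimethyl)silyl]oxy}methyl)-3,5-bis(methoxymethoxy)-6-(3-methylbut-2-en-1-yl)phenyl][3,5-dibromo-2-methoxy-6-(methoxymethoxy)-4-methylphenyl]methanone | CC(C)(C)[Si](C)(C)OCc1c(OCOC)cc(OCOC)c(CC=C(C)C)c1C(=O)c1c(OCOC)c(Br)c(C)c(Br)c1OC | intermediate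
20 | [3,5-dibromo-2-methoxy-6-(methoxymethoxy)-4-methylphenyl][2-(hydroxymethyl)-3,5-bis(methoxymethoxy)-6-(3-methylbut-2-en-1-yl)phenyl]methanone | OCc1c(OCOC)cc(OCOC)c(CC=C(C)C)c1C(=O)c1c(OCOC)c(Br)c(C)c(Br)c1OC | intermediate
21 | 2-[3,5-dibromo-2-methoxy-6-(methoxymethoxy)-4-methylbenzoyl]-4,6-bis(methoxymethoxy)-3-(3-methylbut-2-en-1-yl)benzaldehyde | O=Cc1c(OCOC)cc(OCOC)c(CC=C(C)C)c1C(=O)c1c(OCOC)c(Br)c(C)c(Br)c1OC | intermediate
22 | Pestalone D | COc1c(Br)c(C)c(Br)c(O)c1C(=O)c1c(C=O)c(O)cc(O)c1CC=C(C)C | target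

**Step count and weak points**

Total step count: 15. Longest linear sequence: 14 steps (steps 1–6 and 8–15, from 1 to 22).

Step 8 is the most likely to fail, because the phenolate carbon and the aldehyde are both flanked by two ortho substituents and the addition may be slow. The fallback replaces the enolate by an aryl Grignard reagent. It sets out from phenol 12: iodination at the only free ring carbon (NIS, MeCN, 0 °C) gives 2,4-dibromo-6-iodo-5-methoxy-3-methylphenol F1. MOMCl/i-Pr2NEt then gives 1,3-dibromo-5-iodo-4-methoxy-6-(methoxymethoxy)-2-methylbenzene F2. Selective iodine–magnesium exchange (i-PrMgCl·LiCl, THF, −40 °C, aryl bromides untouched) gives [3,5-dibromo-2-methoxy-6-(methoxymethoxy)-4-methylphenyl]magnesium chloride F3. This adds to the aldehyde of 10 to give the chloromagnesium alkoxide of the open-chain hydroxy ester F4, which lactonises on warming. The fallback comes back to the route at the MOM-protected phthalide 16, so step 9 is not needed.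

Step 4 is the second risk, because copper-mediated prenyl transfer can give SN2′ (reverse-prenyl) or Wurtz by-products. The fallback builds the side chain in two stages from dibromide 4. Br/Li exchange to aryllithium 5 and trapping with allyl bromide (CuBr·SMe2 cat., THF, −78 → 0 °C; SN2 and SN2′ give the same product) gives 2-allyl-6-bromo-3,5-bis(methoxymethoxy)benzaldehyde dimethyl acetal F5. Olefin cross-metathesis with 2-methyl-2-butene (Grubbs II, CH2Cl2, 40 °C) then turns the allyl into the prenyl group and comes back to the route at 7.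

Step 15 is the third risk, because aqueous acid may cyclise the prenyl group onto the freed neighbouring OH (chroman) or damage the keto-aldehyde. The fallback avoids Brønsted acid and sets out from 21. TESOTf/2,2′-bipyridyl (CH2Cl2, 0 °C) exchanges the three aryl MOM ethers for silyl ethers to give 2-[3,5-dibromo-2-methoxy-4-methyl-6-(triethylsilyloxy)benzoyl]-3-(3-methylbut-2-en-1-yl)-4,6-bis(triethylsilyloxy)benzaldehyde F6. HF·pyridine (THF, 0 °C) then removes the silyl groups and comes back to the route at 22.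

**Further compounds**
F1 | step 8 | 2,4-dibromo-6-iodo-5-methoxy-3-methylphenol | COc1c(I)c(O)c(Br)c(C)c1Br
F2 | step 8 | 1,3-dibromo-5-iodo-4-methoxy-6-(methoxymethoxy)-2-methylbenzene | COCOc1c(I)c(OC)c(Br)c(C)c1Br
F3 | step 8 | [3,5-dibromo-2-methoxy-6-(methoxymethoxy)-4-methylphenyl]magnesium chloride | COCOc1c([Mg]Cl)c(OC)c(Br)c(C)c1Br
F4 | step 8 | rac-methyl 2-{[3,5-dibromo-2-methoxy-6-(methoxymethoxy)-4-methylphenyl](chloromagnesiooxy)methyl}-4,6-bis(methoxymethoxy)-3-(3-methylbut-2-en-1-yl)benzoate | COC(=O)c1c(OCOC)cc(OCOC)c(CC=C(C)C)c1C(O[Mg]Cl)c1c(OCOC)c(Br)c(C)c(Br)c1OC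
F5 | step 4 | 2-allyl-6-bromo-3,5-bis(methoxymethoxy)benzaldehyde dimethyl acetal | COCOc1cc(OCOC)c(CC=C)c(C(OC)OC)c1Br
F6 | step 15 | 2-[3,5-dibromo-2-methoxy-4-methyl-6-(triethylsilyloxy)benzoyl]-3-(3-methylbut-2-en-1-yl)-4,6-bis(triethylsilyloxy)benzaldehyde | CC[Si](CC)(CC)Oc1cc(O[Si](CC)(CC)CC)c(CC=C(C)C)c(C(=O)c2c(O[Si](CC)(CC)CC)c(Br)c(C)c(Br)c2OC)c1C=O
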